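The pyran ring C of the robinetinidol unit is disconnected across C2–C3 and C4–C4a. An aryl oxocarbenium ion (C4a=C8a–O1=C2, a cationic 2-oxadiene), made from a mixed O-aryl O-methyl acetal, adds to an (E)-enol acetate that already carries the complete benzylated gallocatechin unit on C4 (oxa-Povarov reaction). The step exploits the phloroglucinol ring D, which stabilises a cation at C4, and the free position C4a of ring A, para to O7 and ortho to O1. One operation closes ring C and sets C2, C3 and the interflavan carbon C4 all-trans; a chiral acid steers the face. Deacetylation and hydrogenolysis finish the synthesis.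

Key step: step 8

Assumption: (+)-gallocatechin (2R,3S), 3-(benzyloxy)phenol and 3,4,5-tris(benzyloxy)benzaldehyde are taken as purchasable; flavan numbering is used, with rings A (benzo), C (pyran) and B (pyrogallol) in the robinetinidol unit and rings D, F and E in the gallocatechin unit.

Step 1
Reactants: 1 (+)-gallocatechin
Product: 2 5,7,3',4',5'-penta-O-benzylgallocatechin (3-OH free)
Conditions: BnBr (5.5 equiv), K2CO3, DMF, 0 °C to rt, argon
Reagents that add atoms: benzyl bromide BrCc1ccccc1
Why: Williamson ether synthesis in which K2CO3 deprotonates only the five phenols, so the secondary 3-OH stays free and C2 and C3 are untouched.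

Step 2
Reactants: 2 5,7,3',4',5'-penta-O-benzylgallocatechin
Product: 3 3,5,7,3',4',5'-hexa-O-benzylgallocatechin
Conditions: NaH, BnBr, n-Bu4NI (cat.), THF/DMF, 0 °C to rt
Reagents that add atoms: benzyl bromide BrCc1ccccc1
Why: Williamson ether synthesis on the sodium alkoxide caps the last hydroxyl as a benzyl ether that should survive the later base, organolithium and acid steps, and with no free phenol left ring F cannot open and epimerise.

Step 3
Reactants: 3 3,5,7,3',4',5'-hexa-O-benzylgallocatechin
Product: 4 8-formyl-3,5,7,3',4',5'-hexa-O-benzylgallocatechin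
Conditions: POCl3, DMF, ClCH2CH2Cl, 0 °C to 40 °C; then aq. NaOAc
Reagents that add atoms: N,N-dimethylformamide CN(C)C=O (formyl carbon); water O (carbonyl oxygen)
Why: Vilsmeier–Haack formylation should take place on the phloroglucinol ring D, the most electron-rich arene, and favour C8 over C6 as other electrophilic substitutions of 5,7-di-O-alkylflavans do.

Step 4
Reactants: 4 8-formyl-3,5,7,3',4',5'-hexa-O-benzylgallocatechin
Product: 6 potassium (E)-2-(hexa-O-benzylgallocatechin-8-yl)ethenyltrifluoroborate, via alkenyl pinacol boronate 5 (not isolated)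
Conditions: CH2(Bpin)2, lithium 2,2,6,6-tetramethylpiperidide (from 2,2,6,6-tetramethylpiperidine and n-BuLi), THF, 0 °C, then 4, −78 °C to rt; then aq. KHF2, MeOH, rt
Reagents that add atoms: bis(4,4,5,5-tetramethyl-1,3,2-dioxaborolan-2-yl)methane CC1(C)OB(CB2OC(C)(C)C(C)(C)O2)OC1(C)C; potassium hydrogen difluoride F.[F-].[K+]
Why: boron-Wittig olefination of the aldehyde with the lithiated bis(boryl)methane should give the (E)-alkenyl boronate by syn elimination of the borate from the less hindered adduct, and KHF2 converts it into the trifluoroborate salt without touching the double-bond geometry.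

Step 5
Reactants: 6 potassium (E)-2-(hexa-O-benzylgallocatechin-8-yl)ethenyltrifluoroborate
Product: 7 (E)-2-(hexa-O-benzylgallocatechin-8-yl)ethenyl acetate
Conditions: AcOH, CuBr (10 mol%), DMAP (20 mol%), 4 Å MS, O2 (1 atm), CH2Cl2, 40 °C
Reagents that add atoms: acetic acid CC(=O)O
Why: copper-catalysed oxidative C–O coupling of an alkenyltrifluoroborate with a carboxylic acid (Chan–Lam type) should replace boron by acetate with retention of the (E)-geometry, because transmetalation and reductive elimination both occur at the same vinyl carbon.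

Step 6
Reactants: 8 3,4,5-tris(benzyloxy)benzaldehyde
Product: 9 3,4,5-tris(benzyloxy)benzaldehyde dimethyl acetal
Conditions: HC(OMe)3, MeOH, p-TsOH·H2O (cat.), rt; Et3N quench
Reagents that add atoms: methanol CO; trimethyl orthoformate COC(OC)OC
Why: acid-catalysed acetalisation, driven to completion by the orthoformate as water scavenger; no stereocenter is involved.

Step 7
Reactants: 9 3,4,5-tris(benzyloxy)benzaldehyde dimethyl acetal; 10 3-(benzyloxy)phenol
Product: 12 racemic O-[3-(benzyloxy)phenyl] O-methyl acetal of 3,4,5-tris(benzyloxy)benzaldehyde, via α-chloro ether 11 (not isolated)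
Conditions: AcCl (1.0 equiv), ZnBr2 (cat.), CH2Cl2, rt; then sodium 3-(benzyloxy)phenoxide (from 10 and NaH, THF), 0 °C to rt
Reagents that add atoms: none
Why: ZnBr2-catalysed cleavage of the dimethyl acetal by the acyl chloride gives the α-chloro ether, which alkylates the phenoxide on oxygen as in MOM protection of phenols; the acetal carbon forms as a racemate, which does not matter because it becomes planar in step 8.

Step 8
Reactants: 7 (E)-2-(hexa-O-benzylgallocatechin-8-yl)ethenyl acetate; 12 racemic O-[3-(benzyloxy)phenyl] O-methyl acetal of 3,4,5-tris(benzyloxy)benzaldehyde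
Product: 15 (2R,3S,4S)-3-O-acetyl-7,3',4',5'-tetra-O-benzylrobinetinidol-(4α→8)-hexa-O-benzylgallocatechin, via aryl oxocarbenium ion 13 (not isolated), via benzylic cation 14 (not isolated)
Conditions: 7 (1.0 equiv), 12 (1.3 equiv), chiral confined imidodiphosphorimidate Brønsted acid (5 mol%), 5 Å MS, CH2Cl2, −60 °C to −30 °C
Reagents that add atoms: none
Why: Proposed new method: the acid ionises 12 by loss of methanol to the aryl oxocarbenium ion 13, a cationic 2-oxadiene (C4a=C8a–O1=C2); its carbon C2 is attacked by the acetoxy-bearing carbon of 7, because ring D with its three oxygens stabilises the charge developing at C4 far better than the acetoxy group could stabilise one at C3, and cation 14 is then captured by ring A at the position para to its benzyloxy group, with loss of the proton that regenerates the acid. The closest known reaction types are the SnCl4-promoted oxa-Povarov reaction of aryl mixed acetals with styrenes, the chiral Brønsted acid catalysed aza-Povarov reaction of enol derivatives and Prins-type additions of styrenes to oxocarbenium ions paired with confined chiral anions; what has not been shown is control of the oxocarbenium face by a chiral anion in the oxa-Povarov manifold. Ring C is the only ring closed: formally an inverse-electron-demand [4+2] addition, in fact stepwise, the second bond by a six-membered Friedel–Crafts closure (6-exo-trig with respect to the cationic C4, the arene double bond lying inside the new ring). C2 is set by the chiral anion, which must leave the Si face of the oxocarbenium carbon open to give 2R (the antipode of the acid that does so is selected in a test run); C3 follows from the (E)-geometry and an open transition state with ring B anti to the acetoxy group (2,3-trans); C4 is set in the closure through the chair-like arrangement with all three substituents equatorial, reinforced by the acetate carbonyl bridging C4 on the face opposite to ring A (3,4-trans). The step needs site selectivity for the alkene over the free C6–H of ring D (the styrene terminus conjugated to ring D is the stronger nucleophile), closure para and not ortho to the benzyloxy group of ring A (the position between the two oxygens is hindered) and face selectivity (catalyst); because ring F of 7 is enantiopure, a product of attack on the other face is a diastereomer and should be removable by chromatography.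

Step 9
Reactants: 15 (2R,3S,4S)-3-O-acetyl-7,3',4',5'-tetra-O-benzylrobinetinidol-(4α→8)-hexa-O-benzylgallocatechin
Product: 16 7,3',4',5'-tetra-O-benzylrobinetinidol-(4α→8)-hexa-O-benzylgallocatechin (upper 3-OH free)
Conditions: K2CO3 (cat.), MeOH/THF, rt
Reagents that add atoms: none
Why: base-catalysed transesterification (methanolysis) should remove the secondary acetate, while benzyl ethers and all five stereocenters are inert to K2CO3 in methanol.

Step 10
Reactants: 16 7,3',4',5'-tetra-O-benzylrobinetinidol-(4α→8)-hexa-O-benzylgallocatechin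
Product: 17 robinetinidol-(4α→8)-gallocatechin
Conditions: H2 (1 atm), Pd(OH)2/C, THF/MeOH/H2O, rt; filtration and freeze-drying under argon
Reagents that add atoms: none
Why: hydrogenolysis of all ten benzyl ethers under neutral conditions should free the phenols and the lower 3-OH, the C2–O1 and C4–aryl bonds being far slower to cleave, so no stereocenter is affected.

Compound list
1 | (+)-gallocatechin, (2R,3S)-2-(3,4,5-trihydroxyphenyl)chroman-3,5,7-triol | Oc1cc(O)c2c(c1)O[C@H](c1cc(O)c(O)c(O)c1)[C@@H](O)C2 | starting material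
2 | (2R,3S)-5,7-bis(benzyloxy)-2-[3,4,5-tris(benzyloxy)phenyl]chroman-3-ol (penta-O-benzylgallocatechin) | c1ccccc1COc1cc(OCc2ccccc2)c2c(c1)O[C@H](c1cc(OCc3ccccc3)c(OCc3ccccc3)c(OCc3ccccc3)c1)[C@@H](O)C2 | intermediate
3 | (2R,3S)-3,5,7-tris(benzyloxy)-2-[3,4,5-tris(benzyloxy)phenyl]chroman (hexa-O-benzylgallocatechin) | c1ccccc1COc1cc(OCc2ccccc2)c2c(c1)O[C@H](c1cc(OCc3ccccc3)c(OCc3ccccc3)c(OCc3ccccc3)c1)[C@@H](OCc1ccccc1)C2 | intermediate
4 | (2R,3S)-3,5,7-tris(benzyloxy)-2-[3,4,5-tris(benzyloxy)phenyl]chroman-8-carbaldehyde | c1ccccc1COc1cc(OCc2ccccc2)c2c(c1C=O)O[C@H](c1cc(OCc3ccccc3)c(OCc3ccccc3)c(OCc3ccccc3)c1)[C@@H](OCc1ccccc1)C2 | intermediate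
5 | (E)-alkenyl pinacol boronate: 8-[(E)-2-(4,4,5,5-tetramethyl-1,3,2-dioxaborolan-2-yl)ethenyl] derivative of 3 | c1ccccc1COc1cc(OCc2ccccc2)c2c(c1/C=C/B3OC(C)(C)C(C)(C)O3)O[C@H](c1cc(OCc3ccccc3)c(OCc3ccccc3)c(OCc3ccccc3)c1)[C@@H](OCc1ccccc1)C2 | intermediate
6 | potassium (E)-2-[(2R,3S)-3,5,7-tris(benzyloxy)-2-[3,4,5-tris(benzyloxy)phenyl]chroman-8-yl]ethenyltrifluoroborate | c1ccccc1COc1cc(OCc2ccccc2)c2c(c1/C=C/[B-](F)(F)F)O[C@H](c1cc(OCc3ccccc3)c(OCc3ccccc3)c(OCc3ccccc3)c1)[C@@H](OCc1ccccc1)C2.[K+] | intermediate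
7 | (E)-2-[(2R,3S)-3,5,7-tris(benzyloxy)-2-[3,4,5-tris(benzyloxy)phenyl]chroman-8-yl]ethenyl acetate | c1ccccc1COc1cc(OCc2ccccc2)c2c(c1/C=C/OC(C)=O)O[C@H](c1cc(OCc3ccccc3)c(OCc3ccccc3)c(OCc3ccccc3)c1)[C@@H](OCc1ccccc1)C2 | intermediate
8 | 3,4,5-tris(benzyloxy)benzaldehyde | O=Cc1cc(OCc2ccccc2)c(OCc2ccccc2)c(OCc2ccccc2)c1 | starting material
9 | 3,4,5-tris(benzyloxy)benzaldehyde dimethyl acetal | COC(OC)c1cc(OCc2ccccc2)c(OCc2ccccc2)c(OCc2ccccc2)c1 | intermediate
10 | 3-(benzyloxy)phenol | Oc1cccc(OCc2ccccc2)c1 | starting material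
11 | racemic chloro(methoxy)methyl-3,4,5-tris(benzyloxy)benzene (α-chloro ether) | COC(Cl)c1cc(OCc2ccccc2)c(OCc2ccccc2)c(OCc2ccccc2)c1 | intermediate
12 | racemic [3-(benzyloxy)phenoxy](methoxy)methyl-3,4,5-tris(benzyloxy)benzene (mixed acetal) | COC(Oc1cccc(OCc2ccccc2)c1)c1cc(OCc2ccccc2)c(OCc2ccccc2)c(OCc2ccccc2)c1 | intermediate
13 | aryl oxocarbenium ion: [3-(benzyloxy)phenyl][3,4,5-tris(benzyloxy)benzylidene]oxonium | c1ccccc1COc1cccc(c1)[O+]=Cc1cc(OCc2ccccc2)c(OCc2ccccc2)c(OCc2ccccc2)c1 | intermediate
14 | benzylic cation after C2–C3 bond formation (C4 cation on ring D, C2 and C3 configured as in 15) | c1ccccc1COc1cccc(c1)O[C@H](c1cc(OCc3ccccc3)c(OCc3ccccc3)c(OCc3ccccc3)c1)[C@@H](OC(C)=O)[CH+]c1c(OCc2ccccc2)cc(OCc2ccccc2)c2c1O[C@H](c1cc(OCc3ccccc3)c(OCc3ccccc3)c(OCc3ccccc3)c1)[C@@H](OCc1ccccc1)C2 | intermediate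
15 | (2R,3S,4S)-7-(benzyloxy)-2-[3,4,5-tris(benzyloxy)phenyl]-4-[(2R,3S)-3,5,7-tris(benzyloxy)-2-[3,4,5-tris(benzyloxy)phenyl]chroman-8-yl]chroman-3-yl acetate | c1ccccc1COc1ccc2c(c1)O[C@H](c1cc(OCc3ccccc3)c(OCc3ccccc3)c(OCc3ccccc3)c1)[C@@H](OC(C)=O)[C@@H]2c1c(OCc2ccccc2)cc(OCc2ccccc2)c2c1O[C@H](c1cc(OCc3ccccc3)c(OCc3ccccc3)c(OCc3ccccc3)c1)[C@@H](OCc1ccccc1)C2 | intermediate
16 | (2R,3S,4S)-7-(benzyloxy)-2-[3,4,5-tris(benzyloxy)phenyl]-4-[(2R,3S)-3,5,7-tris(benzyloxy)-2-[3,4,5-tris(benzyloxy)phenyl]chroman-8-yl]chroman-3-ol | c1ccccc1COc1ccc2c(c1)O[C@H](c1cc(OCc3ccccc3)c(OCc3ccccc3)c(OCc3ccccc3)c1)[C@@H](O)[C@@H]2c1c(OCc2ccccc2)cc(OCc2ccccc2)c2c1O[C@H](c1cc(OCc3ccccc3)c(OCc3ccccc3)c(OCc3ccccc3)c1)[C@@H](OCc1ccccc1)C2 | intermediate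
17 | robinetinidol-(4α→8)-gallocatechin, (2R,3S,4S)-2-(3,4,5-trihydroxyphenyl)-4-[(2R,3S)-3,5,7-trihydroxy-2-(3,4,5-trihydroxyphenyl)chroman-8-yl]chroman-3,7-diol | Oc1ccc2c(c1)O[C@H](c1cc(O)c(O)c(O)c1)[C@@H](O)[C@@H]2c1c(O)cc(O)c2c1O[C@H](c1cc(O)c(O)c(O)c1)[C@@H](O)C2 | target

Total steps: 10. Longest linear sequence: 8 steps (steps 1 to 5, then 8, 9 and 10).

Steps most likely to fail

Step 8. The chiral acid may fail to discriminate the two faces of the oxocarbenium ion or fail to turn over, and ring D may be alkylated at C6 instead of the alkene reacting. The fallback gives up the cycloaddition and forms the interflavan bond by the classical cationic coupling of a flavan-3,4-diol with a flavan-3-ol. It sets out from 3. (2R,3R)-Dihydrorobinetin F1, which is bought, is benzylated on its four phenols (BnBr, K2CO3, DMF) to 7,3',4',5'-tetra-O-benzyldihydrorobinetin F2. NaBH4 (MeOH/THF, 0 °C) should reduce the ketone to the 2,3-trans-3,4-trans flavan-3,4-diol F3. F3 is ionised at C4 with TMSOTf (CH2Cl2, −78 °C) in the presence of an excess of 3, whose C8 should attack the cation mainly trans to the 3-hydroxyl. After separation from the 4β isomer the route is rejoined at 16.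

Step 5. The electron-rich alkenyl boron species may lose boron by protonation before the C–O coupling, or the substrate may be oxidised by copper and O2. The fallback avoids boron and sets out from 4. A Wittig reaction with Ph3P=CHOMe (from (methoxymethyl)triphenylphosphonium chloride and KOtBu, THF) gives the enol methyl ether F4 as an E/Z mixture. Mild hydrolysis (HCO2H, wet THF, rt) gives the arylacetaldehyde F5. O-Acetylation of its enolate (Ac2O, KOAc, 100 °C) should give the enol acetate, from which the (E)-isomer, favoured by the two ortho substituents of ring D, is isolated; this is 7.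

Step 7. The electron-rich α-chloro ether may condense with itself, the phenoxide may be alkylated on carbon, or the acid-labile mixed acetal may be lost on isolation. The fallback forms the acetal carbon by oxidation instead of substitution and sets out from 8 and 10. NaBH4 (MeOH/THF) reduces 8 to 3,4,5-tris(benzyloxy)benzyl alcohol F6. A Mitsunobu reaction with 10 (PPh3, DIAD, THF) gives the aryl benzyl ether F7. DDQ in CH2Cl2/MeOH over 4 Å MS should abstract hydride from the only benzylic position activated by a para oxygen, and methanol traps the cation to return 12.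

Further compounds
F1 | step 8 | (2R,3R)-dihydrorobinetin (bought) | Oc1ccc2c(c1)O[C@H](c1cc(O)c(O)c(O)c1)[C@@H](O)C2=O
F2 | step 8 | (2R,3R)-7-(benzyloxy)-3-hydroxy-2-[3,4,5-tris(benzyloxy)phenyl]chroman-4-one | c1ccccc1COc1ccc2c(c1)O[C@H](c1cc(OCc3ccccc3)c(OCc3ccccc3)c(OCc3ccccc3)c1)[C@@H](O)C2=O
F3 | step 8 | (2R,3S,4R)-7-(benzyloxy)-2-[3,4,5-tris(benzyloxy)phenyl]chroman-3,4-diol | c1ccccc1COc1ccc2c(c1)O[C@H](c1cc(OCc3ccccc3)c(OCc3ccccc3)c(OCc3ccccc3)c1)[C@@H](O)[C@@H]2O
F4 | step 5 | 8-(2-methoxyethenyl)-hexa-O-benzylgallocatechin (E/Z mixture) | c1ccccc1COc1cc(OCc2ccccc2)c2c(c1C=COC)O[C@H](c1cc(OCc3ccccc3)c(OCc3ccccc3)c(OCc3ccccc3)c1)[C@@H](OCc1ccccc1)C2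
F5 | step 5 | 2-[(2R,3S)-3,5,7-tris(benzyloxy)-2-[3,4,5-tris(benzyloxy)phenyl]chroman-8-yl]acetaldehyde | c1ccccc1COc1cc(OCc2ccccc2)c2c(c1CC=O)O[C@H](c1cc(OCc3ccccc3)c(OCc3ccccc3)c(OCc3ccccc3)c1)[C@@H](OCc1ccccc1)C2
F6 | step 7 | 3,4,5-tris(benzyloxy)benzyl alcohol | OCc1cc(OCc2ccccc2)c(OCc2ccccc2)c(OCc2ccccc2)c1
F7 | step 7 | 3-(benzyloxy)phenyl 3,4,5-tris(benzyloxy)benzyl ether | c1ccccc1COc1cccc(c1)OCc1cc(OCc2ccccc2)c(OCc2ccccc2)c(OCc2ccccc2)c1
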